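**Retrosynthetic overview**
1. Rhodisin is EGCG-(4β→8)-EGCG. The C4–C8 interflavan bond is cut last (C4 electrophile of one monomer plus ring A C8 of a second), so both halves come from one monomer, the 4-silyloxy octa-O-benzyl-EGCG 12.
2. Ring C of that monomer is cut at C2–C3 and C4–C4a. The forward step is an asymmetric oxa-Povarov-type [4+2] of an O-aryl oxocarbenium ion (O1=C2, from acetoxy acetal 4) with the enediol-derived alkene 9 (C3=C4, already carrying the gallate, ring D).
3. Enabling feature: C2 carries O1 and ring B, so it is reachable at the aldehyde oxidation level. C3 carries the gallate oxygen. C4 is benzylic to phloroglucinol ring A, whose C4a lies ortho to O1 and O5 and para to O7, and the two ortho carbons of that ring are equivalent.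
4. The C4–O bond left by the key step is reduced for the lower unit (C4 = CH2) and ionised, with participation of the neighbouring gallate, for the 4→8 coupling in the upper unit.
5. Ring order: rings A, B and D are bought as benzyl ethers; ring C forms in step 5; the interflavan bond forms in step 7; global debenzylation is step 8.

Key step: step 5

Assumption: compounds 1, 2 and 5 are taken as purchasable (each is one benzylation away from gallic aldehyde, phloroglucinol or gallic acid), and compound 12 is carried as a mixture of C4 epimers because the C4–O bond is ionised in steps 6 and 7 and both epimers converge there.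

**Route**

Step 1
Reactants: 1 3,4,5-tris(benzyloxy)benzaldehyde; 2 3,5-bis(benzyloxy)phenol
Product: 4 [3,5-bis(benzyloxy)phenoxy][3,4,5-tris(benzyloxy)phenyl]methyl acetate (racemic acetoxy acetal), via chloro ester 3 (not isolated)
Conditions: AcCl (1.0 equiv), ZnCl2 (2 mol %), CH2Cl2, −20 to 0 °C; then 2, i-Pr2NEt, CH2Cl2, −40 to 0 °C
Reagents that add atoms: acetyl chloride CC(=O)Cl
Why: ZnCl2-catalysed addition of the acyl chloride across the aldehyde C=O gives the ionisable benzylic chloro ester, which O-alkylates the phenol (acyloxyalkylation of a phenol, SN1-like); the acetal carbon is stereogenic but is planarised in step 5, so the racemate is used.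

Step 2
Reactants: 5 3,4,5-tris(benzyloxy)benzoic acid
Product: 6 allyl 3,4,5-tris(benzyloxy)benzoate
Conditions: allyl bromide, K2CO3, DMF, rt
Reagents that add atoms: allyl bromide C=CCBr
Why: SN2 O-alkylation of the carboxylate by an allylic halide, with no competing site in the molecule.

Step 3
Reactants: 6 allyl 3,4,5-tris(benzyloxy)benzoate
Product: 8 2-oxoethyl 3,4,5-tris(benzyloxy)benzoate, via diol 7 (not isolated)
Conditions: K2OsO4·2H2O (2 mol %), NaIO4 (4 equiv), 2,6-lutidine, 1,4-dioxane/H2O 3:1, rt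
Reagents that add atoms: sodium periodate [Na+].[O-]I(=O)(=O)=O (oxygen of the new aldehyde, delivered through the osmium catalyst)
Why: Lemieux–Johnson oxidative cleavage (dihydroxylation, then periodate glycol cleavage) of the terminal alkene; benzyl ethers and the aryl ester are inert and 2,6-lutidine suppresses over-oxidation.

Step 4
Reactants: 8 2-oxoethyl 3,4,5-tris(benzyloxy)benzoate
Product: 9 (Z)-2-[(tert-butyldimethylsilyl)oxy]ethenyl 3,4,5-tris(benzyloxy)benzoate
Conditions: TBSOTf (1.2 equiv), Et3N (2 equiv), CH2Cl2, −78 to 0 °C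
Reagents that add atoms: tert-butyldimethylsilyl trifluoromethanesulfonate CC(C)(C)[Si](C)(C)OS(=O)(=O)C(F)(F)F
Why: soft enolisation and O-silylation of an α-acyloxy aldehyde; the (Z)-enol silane is expected to predominate, as is usual for α-oxygenated acetaldehydes, and any (E)-isomer is removed on Et3N-deactivated silica.

Step 5
Reactants: 4 [3,5-bis(benzyloxy)phenoxy][3,4,5-tris(benzyloxy)phenyl]methyl acetate; 9 (Z)-2-[(tert-butyldimethylsilyl)oxy]ethenyl 3,4,5-tris(benzyloxy)benzoate
Product: 12 5,7-bis(benzyloxy)-4-[(tert-butyldimethylsilyl)oxy]-2-[3,4,5-tris(benzyloxy)phenyl]chroman-3-yl 3,4,5-tris(benzyloxy)benzoate (2R,3S; 2,3-cis; C4 epimers), via aryl oxocarbenium ion 10 (not isolated), via silyloxocarbenium ion 11 (not isolated)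
Conditions: IDPi acid (5 mol %, of the enantiomeric series that gives the 2R,3S product; imidodiphosphorimidate built from two like-handed 3,3'-bis[3,5-bis(trifluoromethyl)phenyl]-BINOL units, N-triflyl on both phosphorus atoms), 9 (1.5 equiv), toluene, −78 °C, slow addition of 4
Reagents that add atoms: none
Why: Proposed new method: the chiral acid protonates the acetate of 4 and acetic acid leaves, giving the O-aryl benzylic oxocarbenium ion 10 paired with the confined chiral anion; the enol silane 9 attacks C2 through its acyloxy-bearing carbon (the carbon beta to the silyloxy donor) and forms C2–C3, and the resulting O-silyl oxocarbenium ion 11 is captured at C4 by the ring A carbon ortho to the acetal oxygen, which forms C4–C4a and returns the proton to the catalyst. The closest known reaction types are the oxa-Povarov reaction (acid-promoted formal [4+2] of aryl oxocarbenium ions with alkenes to chromans) and the chiral imidodiphosphorimidate-catalysed Mukaiyama-type addition of enol silanes to oxocarbenium ions released from acetoxy acetals; new is their union on an acyclic O-aryl acetal with an enediol-derived alkene. Ring C closes by a 6-exo-trig Friedel–Crafts (Prins-type) attack of the arene on the C4=O+ carbon, the whole being a stepwise inverse-electron-demand [4+2] in which O1=C2 and C8a=C4a form the four-atom component. C2 and C3 arise together in the C2–C3 bond formation: the 2,3-cis relation should follow from the endo approach of the (Z)-alkene to the (E)-oxocarbenium ion, and the absolute sense from the face of 10 left open by the chiral anion (the catalyst antipode that leads to the EGCG series cannot be predicted with certainty and is fixed in the first run by hydrogenolysis of a sample of 14 and comparison with natural EGCG); C4 forms as an epimer mixture that is erased later. The step needs site selectivity in the alkene, secured because silyloxy is a far stronger donor than acyloxy; chemoselective ionisation, secured because acetate is the only good leaving group; and a single ring-closure site, secured because the two ortho carbons of the symmetric 3,5-bis(benzyloxy)phenoxy ring are equivalent and each is activated by three oxygens.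

Compound 12 is divided: about three quarters goes to step 6, the rest to step 7.

Step 6
Reactants: 12 4-silyloxy octa-O-benzyl-EGCG (C4 epimers)
Product: 14 (2R,3R)-5,7-bis(benzyloxy)-2-[3,4,5-tris(benzyloxy)phenyl]chroman-3-yl 3,4,5-tris(benzyloxy)benzoate (octa-O-benzyl-EGCG), via flavan-4-yl cation 13 (not isolated)
Conditions: Et3SiH (3 equiv), BF3·OEt2 (20 mol %), CH2Cl2, −78 to −30 °C
Reagents that add atoms: none
Why: ionic hydrogenation, in which the C4–OSi bond ionises to a benzylic cation stabilised by the ortho and para oxygens of ring A and the silane, present in excess, delivers hydride to C4 to give CH2; C2 and C3 are not touched.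

Step 7
Reactants: 12 4-silyloxy octa-O-benzyl-EGCG (C4 epimers; electrophile); 14 octa-O-benzyl-EGCG (nucleophile, 3 equiv, excess recovered)
Product: 16 hexadeca-O-benzylrhodisin (upper unit 2R,3R,4R; lower unit 2R,3R; 4β→8 linked), via dioxolanylium ion 15 (not isolated)
Conditions: TMSOTf (0.5 equiv), CH2Cl2, −78 to −40 °C
Reagents that add atoms: none
Why: Lewis acid-mediated Friedel–Crafts interflavan coupling with neighbouring-group participation, in which the carbonyl oxygen of the 3-O-galloyl group closes onto C4 on the α face as the silyloxy group of either epimer leaves, and C8 of 14 (the most nucleophilic and least hindered ring A position) opens the resulting cis-fused dioxolanylium ion at C4 from the β face with inversion, anti to the C3 oxygen and to the C2 aryl group, so that C4 is set as 4R (3,4-trans).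

Step 8
Reactants: 16 hexadeca-O-benzylrhodisin
Product: 17 rhodisin
Conditions: H2 (1 atm), Pd(OH)2/C, THF/MeOH/H2O 20:1:1, rt
Reagents that add atoms: none
Why: hydrogenolysis of the sixteen benzyl ethers under neutral conditions; the gallate esters, the interflavan bond and the five stereocentres are inert.

**Compound list**
1 | 3,4,5-tris(benzyloxy)benzaldehyde | O=Cc1cc(OCc2ccccc2)c(OCc2ccccc2)c(OCc2ccccc2)c1 | starting material
2 | 3,5-bis(benzyloxy)phenol | Oc1cc(OCc2ccccc2)cc(OCc2ccccc2)c1 | starting material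
3 | chloro[3,4,5-tris(benzyloxy)phenyl]methyl acetate (racemic) | CC(=O)OC(Cl)c1cc(OCc2ccccc2)c(OCc2ccccc2)c(OCc2ccccc2)c1 | intermediate
4 | [3,5-bis(benzyloxy)phenoxy][3,4,5-tris(benzyloxy)phenyl]methyl acetate (racemic) | CC(=O)OC(Oc1cc(OCc2ccccc2)cc(OCc2ccccc2)c1)c1cc(OCc2ccccc2)c(OCc2ccccc2)c(OCc2ccccc2)c1 | intermediate
5 | 3,4,5-tris(benzyloxy)benzoic acid | OC(=O)c1cc(OCc2ccccc2)c(OCc2ccccc2)c(OCc2ccccc2)c1 | starting material
6 | allyl 3,4,5-tris(benzyloxy)benzoate | C=CCOC(=O)c1cc(OCc2ccccc2)c(OCc2ccccc2)c(OCc2ccccc2)c1 | intermediate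
7 | 2,3-dihydroxypropyl 3,4,5-tris(benzyloxy)benzoate (racemic) | OCC(O)COC(=O)c1cc(OCc2ccccc2)c(OCc2ccccc2)c(OCc2ccccc2)c1 | intermediate
8 | 2-oxoethyl 3,4,5-tris(benzyloxy)benzoate | O=CCOC(=O)c1cc(OCc2ccccc2)c(OCc2ccccc2)c(OCc2ccccc2)c1 | intermediate
9 | (Z)-2-[(tert-butyldimethylsilyl)oxy]ethenyl 3,4,5-tris(benzyloxy)benzoate | CC(C)(C)[Si](C)(C)O/C=C\OC(=O)c1cc(OCc2ccccc2)c(OCc2ccccc2)c(OCc2ccccc2)c1 | intermediate
10 | (E)-[3,5-bis(benzyloxy)phenyl][3,4,5-tris(benzyloxy)benzylidene]oxonium ion (counter-ion: catalyst anion) | c1c(OCc2ccccc2)cc(OCc2ccccc2)cc1/[O+]=C/c1cc(OCc2ccccc2)c(OCc2ccccc2)c(OCc2ccccc2)c1 | intermediate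
11 | open-chain O-silyl oxocarbenium ion after C2–C3 bond formation (C2 and C3 as in EGCG; counter-ion: catalyst anion) | O=C(O[C@H](C=[O+][Si](C)(C)C(C)(C)C)[C@H](Oc1cc(OCc2ccccc2)cc(OCc2ccccc2)c1)c1cc(OCc2ccccc2)c(OCc2ccccc2)c(OCc2ccccc2)c1)c1cc(OCc2ccccc2)c(OCc2ccccc2)c(OCc2ccccc2)c1 | intermediate
12 | (2R,3S)-5,7-bis(benzyloxy)-4-[(tert-butyldimethylsilyl)oxy]-2-[3,4,5-tris(benzyloxy)phenyl]chroman-3-yl 3,4,5-tris(benzyloxy)benzoate, 2,3-cis, both C4 epimers (C3 is S only because the silyloxy-bearing C4 outranks C2; the spatial arrangement is that of EGCG) | O=C(O[C@@H]1C(O[Si](C)(C)C(C)(C)C)c2c(OCc3ccccc3)cc(OCc3ccccc3)cc2O[C@@H]1c1cc(OCc2ccccc2)c(OCc2ccccc2)c(OCc2ccccc2)c1)c1cc(OCc2ccccc2)c(OCc2ccccc2)c(OCc2ccccc2)c1 | intermediate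
13 | octa-O-benzyl-EGCG flavan-4-yl cation (C2 and C3 as in EGCG) | O=C(O[C@@H]1[CH+]c2c(OCc3ccccc3)cc(OCc3ccccc3)cc2O[C@@H]1c1cc(OCc2ccccc2)c(OCc2ccccc2)c(OCc2ccccc2)c1)c1cc(OCc2ccccc2)c(OCc2ccccc2)c(OCc2ccccc2)c1 | intermediate
14 | (2R,3R)-5,7-bis(benzyloxy)-2-[3,4,5-tris(benzyloxy)phenyl]chroman-3-yl 3,4,5-tris(benzyloxy)benzoate (octa-O-benzyl-EGCG) | O=C(O[C@@H]1Cc2c(OCc3ccccc3)cc(OCc3ccccc3)cc2O[C@@H]1c1cc(OCc2ccccc2)c(OCc2ccccc2)c(OCc2ccccc2)c1)c1cc(OCc2ccccc2)c(OCc2ccccc2)c(OCc2ccccc2)c1 | intermediate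
15 | cis-fused 2-[3,4,5-tris(benzyloxy)phenyl]-1,3-dioxolan-2-ylium (acyloxonium) ion across C3–C4 of the octa-O-benzyl flavan (galloyl carbonyl oxygen bonded to C4 on the α face, syn to the C3–O bond; C2 and C3 as in EGCG; counter-ion: triflate) | [O+]1=C(c2cc(OCc3ccccc3)c(OCc3ccccc3)c(OCc3ccccc3)c2)O[C@@H]2[C@H]1c1c(OCc3ccccc3)cc(OCc3ccccc3)cc1O[C@@H]2c1cc(OCc2ccccc2)c(OCc2ccccc2)c(OCc2ccccc2)c1 | intermediate
16 | hexadeca-O-benzylrhodisin (upper unit 2R,3R,4R; lower unit 2R,3R; C4 of the upper unit bonded to C8 of the lower unit) | O=C(O[C@@H]1[C@@H](c2c(OCc4ccccc4)cc(OCc4ccccc4)c3c2O[C@H](c2cc(OCc4ccccc4)c(OCc4ccccc4)c(OCc4ccccc4)c2)[C@H](OC(=O)c2cc(OCc4ccccc4)c(OCc4ccccc4)c(OCc4ccccc4)c2)C3)c2c(OCc4ccccc4)cc(OCc4ccccc4)cc2O[C@@H]1c1cc(OCc4ccccc4)c(OCc4ccccc4)c(OCc4ccccc4)c1)c1cc(OCc4ccccc4)c(OCc4ccccc4)c(OCc4ccccc4)c1 | intermediate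
17 | rhodisin, EGCG-(4β→8)-EGCG | O=C(O[C@@H]1[C@@H](c2c(O)cc(O)c3c2O[C@H](c2cc(O)c(O)c(O)c2)[C@H](OC(=O)c2cc(O)c(O)c(O)c2)C3)c2c(O)cc(O)cc2O[C@@H]1c1cc(O)c(O)c(O)c1)c1cc(O)c(O)c(O)c1 | target

**Step count and risks**
Total step count: 8. Longest linear sequence: 7 (steps 2, 3, 4, 5, 6, 7, 8).

Steps most likely to fail:

1. Step 5 (proposed new method). Three things may go wrong:
   - poor endo/exo or facial selectivity in the C2–C3 bond formation (2,3-trans material or low enantiomeric purity);
   - intermolecular arylation of ion 10 by electron-rich ring A carbons, or 5-ring closure of ion 11 onto ring B;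
   - renewed ionisation of the C4–OSi bond of the product by the strong acid.

   Fallback, chiral pool and known chemistry only. It sets out from acid 5 and brings in purchased (−)-epigallocatechin F1. Benzylation of the five phenols (BnBr, K2CO3, DMF) gives 5,7,3',4',5'-penta-O-benzyl-epigallocatechin F2. Steglich esterification of one part of F2 with 5 (DCC, DMAP, CH2Cl2) gives 14, where the route is rejoined for the nucleophile. The other part of F2 is oxidised at C4 with DDQ in the presence of 2-ethoxyethanol (CH2Cl2, rt) to the 4β-(2-ethoxyethoxy) ether F3, which is esterified with 5 in the same way to the gallate F4. F4 takes the place of 12 in step 7 (TMSOTf, 14) and the route is rejoined at 16.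

2. Step 1. C-alkylation of the phenol ring instead of O-alkylation, transacylation of the phenol by the chloro ester, or hydrolytic loss of the acetoxy acetal on isolation.

   Fallback, building the acetal carbon from the acid oxidation level. It sets out from 2 and 5. DCC/DMAP esterification gives 3,5-bis(benzyloxy)phenyl 3,4,5-tris(benzyloxy)benzoate F5. Reduction with DIBAL-H at −78 °C and trapping of the aluminium hemiacetal in the same flask with Ac2O, pyridine and DMAP (reductive acetylation of an ester to an acetoxy acetal) gives 4, where the route is rejoined.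

3. Step 7. Self-condensation of the ionised upper unit with ring A of its own precursor, over-reaction of the dimer to trimers, and erosion of the 3,4-trans selectivity if the gallate does not shield the α face.

   Fallback, capping of the electrophile. It sets out from 12. NBS (CH2Cl2, −20 °C) brominates C8 of ring A to give the 8-bromo derivative F6, which can no longer act as a nucleophile at C8. Coupling of F6 with 14 (TMSOTf, CH2Cl2, −78 to −40 °C) gives the 8-bromo dimer F7. Hydrogenolysis under the conditions of step 8 with Et3N added removes the bromine together with the benzyl groups, and the route is rejoined at 17.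

**Further compounds**
F1 | step 5 | (−)-epigallocatechin, (2R,3R) | O[C@@H]1Cc2c(O)cc(O)cc2O[C@@H]1c1cc(O)c(O)c(O)c1
F2 | step 5 | (2R,3R)-5,7-bis(benzyloxy)-2-[3,4,5-tris(benzyloxy)phenyl]chroman-3-ol (penta-O-benzyl-epigallocatechin) | O[C@@H]1Cc2c(OCc3ccccc3)cc(OCc3ccccc3)cc2O[C@@H]1c1cc(OCc2ccccc2)c(OCc2ccccc2)c(OCc2ccccc2)c1
F3 | step 5 | (2R,3R,4S)-5,7-bis(benzyloxy)-4-(2-ethoxyethoxy)-2-[3,4,5-tris(benzyloxy)phenyl]chroman-3-ol (4β ether, 3,4-trans) | O[C@@H]1[C@@H](OCCOCC)c2c(OCc3ccccc3)cc(OCc3ccccc3)cc2O[C@@H]1c1cc(OCc2ccccc2)c(OCc2ccccc2)c(OCc2ccccc2)c1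
F4 | step 5 | (2R,3R,4S)-5,7-bis(benzyloxy)-4-(2-ethoxyethoxy)-2-[3,4,5-tris(benzyloxy)phenyl]chroman-3-yl 3,4,5-tris(benzyloxy)benzoate | O=C(O[C@@H]1[C@@H](OCCOCC)c2c(OCc3ccccc3)cc(OCc3ccccc3)cc2O[C@@H]1c1cc(OCc2ccccc2)c(OCc2ccccc2)c(OCc2ccccc2)c1)c1cc(OCc2ccccc2)c(OCc2ccccc2)c(OCc2ccccc2)c1
F5 | step 1 | 3,5-bis(benzyloxy)phenyl 3,4,5-tris(benzyloxy)benzoate | O=C(Oc1cc(OCc2ccccc2)cc(OCc2ccccc2)c1)c1cc(OCc2ccccc2)c(OCc2ccccc2)c(OCc2ccccc2)c1
F6 | step 7 | 8-bromo derivative of 12 (C2 and C3 as in 12, C4 epimers) | O=C(O[C@@H]1C(O[Si](C)(C)C(C)(C)C)c2c(OCc3ccccc3)cc(OCc3ccccc3)c(Br)c2O[C@@H]1c1cc(OCc2ccccc2)c(OCc2ccccc2)c(OCc2ccccc2)c1)c1cc(OCc2ccccc2)c(OCc2ccccc2)c(OCc2ccccc2)c1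
F7 | step 7 | 8-bromo derivative of 16 (bromine on C8 of the upper unit; stereocentres as in 16) | O=C(O[C@@H]1[C@@H](c2c(OCc4ccccc4)cc(OCc4ccccc4)c3c2O[C@H](c2cc(OCc4ccccc4)c(OCc4ccccc4)c(OCc4ccccc4)c2)[C@H](OC(=O)c2cc(OCc4ccccc4)c(OCc4ccccc4)c(OCc4ccccc4)c2)C3)c2c(OCc4ccccc4)cc(OCc4ccccc4)c(Br)c2O[C@@H]1c1cc(OCc4ccccc4)c(OCc4ccccc4)c(OCc4ccccc4)c1)c1cc(OCc4ccccc4)c(OCc4ccccc4)c(OCc4ccccc4)c1
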